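Locants follow the geranyllinalool skeleton: vinyl C1=C2, ether carbon C3, epoxide C6–C7, carbocycle C10–C15 (C11–O, C14–Br, C15 gem-dimethyl). Everything rests on cutting the bromocyclohexane at its only CH2–CH2 bond, C12–C13. In one operation the isopropenyl group (C11=C12) of an acyclic, stereodefined 2-bromoalkyl triflate displaces the C13 triflate and the C11 cation is captured by a Boc carbonate on C9, closing the six-membered carbocycle and a trans-fused cyclic carbonate and fixing C11 relative to C10 and C14. The derived 1,3-diol then templates the di-tertiary ether as a dioxane ketal; B-alkyl Suzuki coupling closes the oxecane before epoxidation.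

Key step: step 9

Remark: the locants C1–C15 defined above are used for all intermediates.
Remark (assumption): in step 3 whichever amine antipode puts the (R)-acid in the less soluble salt is meant. The catalyst antipodes named in steps 8 and 17 are taken to deliver the required faces; if a sense is opposite, the antipodal catalyst is used.

Step 1
Reactants: 1 3-methylbut-2-en-1-ol (prenol); 2 3-methylbut-2-enoyl chloride
Product: 3 3-methylbut-2-en-1-yl 3-methylbut-2-enoate (prenyl senecioate)
Conditions: pyridine, DMAP (cat.), CH2Cl2, 0 → 23 °C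
Reagents that add atoms: none
Why: Acylation of the primary allylic alcohol (esterification); pyridine rather than a trialkylamine avoids vinylketene formation and deconjugation of the acyl chloride.

Step 2
Reactants: 3 prenyl senecioate
Product: 6 rac-3,3-dimethyl-2-(prop-1-en-2-yl)pent-4-enoic acid, via silyl ketene acetal 4 (not isolated), via trimethylsilyl ester 5 (not isolated)
Conditions: LiN(iPr)2, THF/DMPU, −78 °C; Me3SiCl; −78 → 23 °C; then 1 M HCl
Reagents that add atoms: none
Why: Ireland–Claisen rearrangement: γ-deprotonation gives the silyl dienol ketene acetal, whose [3,3] shift joins the α-carbon (C10) to the dimethyl-substituted allyl terminus (C15); the temperature is kept at or below 23 °C so that the 1,5-diene does not undergo Cope rearrangement.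

Step 3
Reactants: 6 rac-acid; 7 1-phenylethylamine as a single enantiomer, chosen to crystallise the (R)-acid
Product: 8 1-phenylethylammonium (R)-3,3-dimethyl-2-(prop-1-en-2-yl)pent-4-enoate
Conditions: 7 (1.0 equiv), EtOAc/hexane, two recrystallisations
Reagents that add atoms: none
Why: Classical resolution by fractional crystallisation of diastereomeric ammonium salts; this sets C10.

Step 4
Reactants: 8 ammonium salt
Product: 10 (R)-3,3-dimethyl-2-(prop-1-en-2-yl)pent-4-en-1-ol, via free (R)-acid 9 (not isolated)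
Conditions: 1 M HCl/Et2O partition; then LiAlH4, Et2O, 0 → 23 °C
Reagents that add atoms: none
Why: Liberation of the acid and hydride reduction to the primary alcohol (C9); C10 is not touched.

Step 5
Reactants: 10 (R)-alcohol
Product: 11 tert-butyl (R)-3,3-dimethyl-2-(prop-1-en-2-yl)pent-4-en-1-yl carbonate
Conditions: Boc2O, 1-methylimidazole, toluene, 23 °C
Reagents that add atoms: di-tert-butyl dicarbonate CC(C)(C)OC(=O)OC(=O)OC(C)(C)C
Why: O-tert-butoxycarbonylation installs the carbonate that later terminates the cyclisation and keeps the C9 oxygen non-nucleophilic.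

Step 6
Reactants: 11 carbonate
Product: 13 tert-butyl (R)-5-hydroxy-3,3-dimethyl-2-(prop-1-en-2-yl)pentyl carbonate, via catechol boronate 12 (not isolated)
Conditions: catecholborane, RhCl(PPh3)3 (2 mol %), THF, 0 → 23 °C; then NaBO3·4H2O, THF/H2O
Reagents that add atoms: sodium perborate [Na+].OO[B-](O)(O)O
Why: Rhodium-catalysed hydroboration–oxidation should select the monosubstituted vinyl group over the 1,1-disubstituted isopropenyl group and give the anti-Markovnikov alcohol at C13; a Wacker-type oxidation is avoided because divalent palladium can trigger Cope rearrangement of this 1,5-diene.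

Step 7
Reactants: 13 primary alcohol
Product: 14 tert-butyl (R)-3,3-dimethyl-5-oxo-2-(prop-1-en-2-yl)pentyl carbonate
Conditions: Dess–Martin periodinane, NaHCO3, CH2Cl2, 0 → 23 °C
Reagents that add atoms: none
Why: Dess–Martin oxidation to the aldehyde under buffered, non-epimerising conditions.

Step 8
Reactants: 14 aldehyde
Product: 16 tert-butyl (2R,4R)-4-bromo-5-hydroxy-3,3-dimethyl-2-(prop-1-en-2-yl)pentyl carbonate, via α-bromo aldehyde 15 (not isolated)
Conditions: (2S,5S)-2,5-diphenylpyrrolidine (20 mol %), PhCO2H (20 mol %), 4,4-dibromo-2,6-di-tert-butylcyclohexa-2,5-dienone, CH2Cl2/pentane, −24 °C; then NaBH4, MeOH, −24 → 0 °C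
Reagents that add atoms: 4,4-dibromo-2,6-di-tert-butylcyclohexa-2,5-dien-1-one CC(C)(C)C1=CC(Br)(Br)C=C(C(C)(C)C)C1=O
Why: Enamine-catalysed asymmetric α-bromination sets C14 under catalyst control, and immediate borohydride reduction of the labile α-bromo aldehyde preserves it.

Step 9
Reactants: 16 bromohydrin carbonate
Product: 18 (4aR,6S,8aS)-6-bromo-5,5,8a-trimethylhexahydro-4H-benzo[d][1,3]dioxin-2-one, via primary triflate 17 (not isolated)
Conditions: Tf2O, 2,6-di-tert-butyl-4-methylpyridine, CH2Cl2, −78 °C; then (CF3)2CHOH, −78 → 0 °C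
Reagents that add atoms: none
Why: Triflation gives a 2-bromoalkyl triflate whose C13–O bond ionises with assistance from the vicinal bromine and is displaced by the terminal carbon C12 of the isopropenyl group through a chair transition state, forming the C12–C13 bond and a tertiary C11 cation that the Boc carbonyl oxygen on C9 captures with loss of 2-methylpropene. The closest known reaction types are π-route solvolysis of hex-5-enyl sulfonates, bromonium-initiated cation–olefin cyclisation and Boc-carbonate termination of polyene cyclisations. The carbocycle closes 6-endo-trig with respect to the alkene (exo-tet at C13), and the carbonate ring closes by 6-membered attack of the carbonyl oxygen on the C11 cation. C14 keeps the configuration from step 8 because its C–Br bond is never broken, C10 is a spectator that places CH2OBoc equatorial, and C11 is set by anti addition across C11=C12, the tethered oxygen entering equatorially to give the trans-fused carbonate with axial methyl. The step needs C–C bond formation at C13 rather than at C14 and no oxygen alkylation; neopentyl hindrance at C14 and the six-membered chair available only for C12→C13 secure the first, and the carbonate, whose carbonyl oxygen reaches C11 through a 6-membered ring but C13 only through an 8-membered one, secures the second. The hindered pyridine base and the ionising, weakly nucleophilic fluoro alcohol should suppress elimination and solvent capture.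

Step 10
Reactants: 18 cyclic carbonate
Product: 19 (1S,2R,4S)-4-bromo-2-(hydroxymethyl)-1,3,3-trimethylcyclohexan-1-ol
Conditions: K2CO3, MeOH, 23 °C
Reagents that add atoms: none
Why: Base-mediated methanolysis (transesterification) of the cyclic carbonate; the equatorial bromide has no antiperiplanar hydrogen or reachable internal nucleophile.

Step 11
Reactants: 19 diol; 20 4-(trimethylsilyl)but-3-yn-2-one
Product: 22 (2S,4aR,6S,8aS)-6-bromo-2,5,5,8a-tetramethyl-2-[(trimethylsilyl)ethynyl]hexahydro-4H-benzo[d][1,3]dioxine, via bis(trimethylsilyl) ether 21 (not isolated)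
Conditions: Me3SiOTf (2.2 equiv), 2,6-lutidine, CH2Cl2, −78 → 0 °C; then 20, Me3SiOTf (10 mol %), CH2Cl2, −78 → −20 °C; pyridine
Reagents that add atoms: none
Why: Noyori ketalisation under equilibrating conditions; the linear alkynyl group should take the axial position (syn to the axial C11 methyl) and the methyl the equatorial one, which fixes the ketal carbon, the future C3.

Step 12
Reactants: 22 alkynyl ketal
Product: 23 {(1R,3S,6S)-3-bromo-2,2,6-trimethyl-6-[(R)-3-methyl-5-(trimethylsilyl)pent-1-en-4-yn-3-yl]oxycyclohexyl}methanol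
Conditions: Me2Al(CH=CH2) (3 equiv; from CH2=CHMgBr and Me2AlCl), toluene/CH2Cl2, −78 → 0 °C
Reagents that add atoms: dimethyl(vinyl)aluminium C=C[Al](C)C
Why: Organoaluminium ring cleavage of the dioxane ketal: aluminium binds the less hindered primary oxygen (O9), the C3–O9 bond ionises to a propargyl-stabilised oxocarbenium ion and the vinyl group is delivered from the aluminate to the face vacated by O9 (retention), which should give the di-tertiary ether with (R)-C3 and free the C9 alcohol.

Step 13
Reactants: 23 ether alcohol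
Product: 25 (3R)-3-{[(1S,2S,4S)-4-bromo-2-(but-3-yn-1-yl)-1,3,3-trimethylcyclohexyl]oxy}-3-methyl-5-(trimethylsilyl)pent-1-en-4-yne, via primary triflate 24 (not isolated)
Conditions: Tf2O, 2,6-lutidine, CH2Cl2, −78 °C; then LiCH2C≡CLi (from propyne and n-BuLi), THF, −78 → −40 °C
Reagents that add atoms: 1,3-dilithiopropyne [Li]CC#C[Li]
Why: Triflation and SN2 alkylation at the propargylic carbon of the propyne dianion extend C9 by C8, C7 and C6 as a terminal alkyne; the hindered secondary bromide should not react at low temperature.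

Step 14
Reactants: 25 terminal alkyne
Product: 26 (3R)-3-{[(1S,2S,4S)-4-bromo-2-[(E)-4-iodo-3-methylbut-3-en-1-yl]-1,3,3-trimethylcyclohexyl]oxy}-3-methyl-5-(trimethylsilyl)pent-1-en-4-yne
Conditions: Me3Al, Cp2ZrCl2 (20 mol %), H2O (1 equiv), CH2Cl2, −25 °C; then I2, THF, −25 → 0 °C
Reagents that add atoms: trimethylaluminium C[Al](C)C; iodine II
Why: Zirconium-catalysed syn-methylalumination (Negishi carboalumination) of the terminal alkyne and iodinolysis give the (E)-2-methyl-1-iodoalkene, which fixes the C6=C7 geometry; the silylated internal alkyne and the vinyl group are far less reactive.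

Step 15
Reactants: 26 vinyl iodide
Product: 28 (2R,5E,8aS,10S,12aS)-10-bromo-2,6,9,9,12a-pentamethyl-2-[(trimethylsilyl)ethynyl]-3,4,7,8,8a,9,10,11,12,12a-decahydro-2H-1-benzoxecine, via B-alkyl-9-BBN adduct 27 (not isolated)
Conditions: 9-BBN-H, THF, 23 °C; then slow addition to Pd(dppf)Cl2 (20 mol %), AsPh3, K3PO4, DMF/THF/H2O, 50 °C, 1 mM
Reagents that add atoms: none
Why: Anti-Markovnikov hydroboration of the C3 vinyl group and intramolecular B-alkyl Suzuki–Miyaura coupling form the C5–C6 bond with retention of the vinyl iodide geometry, closing the ten-membered oxecane as the (E)-alkene.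

Step 16
Reactants: 28 macrocyclic silyl alkyne
Product: 30 (2R,5E,8aS,10S,12aS)-10-bromo-2-ethenyl-2,6,9,9,12a-pentamethyl-3,4,7,8,8a,9,10,11,12,12a-decahydro-2H-1-benzoxecine, via terminal alkyne 29 (not isolated)
Conditions: K2CO3, MeOH, 23 °C; then quinoline, Pd/CaCO3–Pb(OAc)2, H2 (1 atm)
Reagents that add atoms: none
Why: Protodesilylation of the alkynylsilane followed by Lindlar semihydrogenation converts the alkyne into the C1=C2 vinyl group; the trisubstituted ring alkene and the alkyl bromide should be inert.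

Step 17
Reactants: 30 diene
Product: 31 target CNP0243863.1, (3R,6S,7S,10S,11S,14S) in the locants used here
Conditions: L-fructose-derived (ent-)Shi ketone (30 mol %), KHSO5 (as 2KHSO5·KHSO4·K2SO4), K2CO3, Bu4NHSO4, MeCN/CH2(OMe)2/aq. buffer pH 10.5, 0 °C
Reagents that add atoms: potassium peroxymonosulfate [K+].OOS(=O)(=O)[O-]
Why: Shi asymmetric epoxidation (chiral dioxirane) is chemoselective for the electron-rich trisubstituted (E)-alkene over the vinyl group and is stereospecific, so the trans relationship of C5 and C8 is carried into the epoxide while the catalyst should select the (6S,7S) face.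

Compound list
1 | 3-methylbut-2-en-1-ol (prenol) | CC(C)=CCO | starting material
2 | 3-methylbut-2-enoyl chloride | CC(C)=CC(=O)Cl | starting material
3 | 3-methylbut-2-en-1-yl 3-methylbut-2-enoate | CC(C)=CCOC(=O)C=C(C)C | intermediate
4 | 3-methyl-1-(3-methylbut-2-enyloxy)-1-(trimethylsilyloxy)buta-1,3-diene | C=C(C)C=C(OCC=C(C)C)O[Si](C)(C)C | intermediate
5 | trimethylsilyl 3,3-dimethyl-2-(prop-1-en-2-yl)pent-4-enoate | C=CC(C)(C)C(C(C)=C)C(=O)O[Si](C)(C)C | intermediate
6 | rac-3,3-dimethyl-2-(prop-1-en-2-yl)pent-4-enoic acid | C=CC(C)(C)C(C(C)=C)C(=O)O | intermediate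
7 | 1-phenylethylamine (single enantiomer; hand of the amine not drawn here or in 8) | CC(N)c1ccccc1 | starting material
8 | 1-phenylethylammonium (R)-3,3-dimethyl-2-(prop-1-en-2-yl)pent-4-enoate | [O-]C(=O)[C@H](C(C)=C)C(C)(C)C=C.CC([NH3+])c1ccccc1 | intermediate
9 | (R)-3,3-dimethyl-2-(prop-1-en-2-yl)pent-4-enoic acid | OC(=O)[C@H](C(C)=C)C(C)(C)C=C | intermediate
10 | (R)-3,3-dimethyl-2-(prop-1-en-2-yl)pent-4-en-1-ol | OC[C@H](C(C)=C)C(C)(C)C=C | intermediate
11 | tert-butyl (R)-3,3-dimethyl-2-(prop-1-en-2-yl)pent-4-en-1-yl carbonate | CC(C)(C)OC(=O)OC[C@H](C(C)=C)C(C)(C)C=C | intermediate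
12 | tert-butyl (R)-5-(1,3,2-benzodioxaborol-2-yl)-3,3-dimethyl-2-(prop-1-en-2-yl)pentyl carbonate | CC(C)(C)OC(=O)OC[C@H](C(C)=C)C(C)(C)CCB1Oc2ccccc2O1 | intermediate
13 | tert-butyl (R)-5-hydroxy-3,3-dimethyl-2-(prop-1-en-2-yl)pentyl carbonate | CC(C)(C)OC(=O)OC[C@H](C(C)=C)C(C)(C)CCO | intermediate
14 | tert-butyl (R)-3,3-dimethyl-5-oxo-2-(prop-1-en-2-yl)pentyl carbonate | CC(C)(C)OC(=O)OC[C@H](C(C)=C)C(C)(C)CC=O | intermediate
15 | tert-butyl (2R,4R)-4-bromo-3,3-dimethyl-5-oxo-2-(prop-1-en-2-yl)pentyl carbonate | CC(C)(C)OC(=O)OC[C@H](C(C)=C)C(C)(C)[C@@H](Br)C=O | intermediate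
16 | tert-butyl (2R,4R)-4-bromo-5-hydroxy-3,3-dimethyl-2-(prop-1-en-2-yl)pentyl carbonate | CC(C)(C)OC(=O)OC[C@H](C(C)=C)C(C)(C)[C@@H](Br)CO | intermediate
17 | (2R,4R)-2-bromo-5-[(tert-butoxycarbonyl)oxy]-3,3-dimethyl-4-(prop-1-en-2-yl)pentyl trifluoromethanesulfonate | CC(C)(C)OC(=O)OC[C@H](C(C)=C)C(C)(C)[C@@H](Br)COS(=O)(=O)C(F)(F)F | intermediate
18 | (4aR,6S,8aS)-6-bromo-5,5,8a-trimethylhexahydro-4H-benzo[d][1,3]dioxin-2-one | O=C1OC[C@H]2C(C)(C)[C@@H](Br)CC[C@]2(C)O1 | intermediate
19 | (1S,2R,4S)-4-bromo-2-(hydroxymethyl)-1,3,3-trimethylcyclohexan-1-ol | OC[C@H]1C(C)(C)[C@@H](Br)CC[C@]1(C)O | intermediate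
20 | 4-(trimethylsilyl)but-3-yn-2-one | CC(=O)C#C[Si](C)(C)C | starting material
21 | bis(trimethylsilyl) ether of 19 | C[Si](C)(C)OC[C@H]1C(C)(C)[C@@H](Br)CC[C@]1(C)O[Si](C)(C)C | intermediate
22 | (2S,4aR,6S,8aS)-6-bromo-2,5,5,8a-tetramethyl-2-[(trimethylsilyl)ethynyl]hexahydro-4H-benzo[d][1,3]dioxine (alkynyl axial, cis to the 8a-methyl) | C[Si](C)(C)C#C[C@@]1(C)OC[C@H]2C(C)(C)[C@@H](Br)CC[C@]2(C)O1 | intermediate
23 | {(1R,3S,6S)-3-bromo-2,2,6-trimethyl-6-[(R)-3-methyl-5-(trimethylsilyl)pent-1-en-4-yn-3-yl]oxycyclohexyl}methanol | OC[C@H]1C(C)(C)[C@@H](Br)CC[C@]1(C)O[C@](C)(C=C)C#C[Si](C)(C)C | intermediate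
24 | trifluoromethanesulfonate of 23 | FC(F)(F)S(=O)(=O)OC[C@H]1C(C)(C)[C@@H](Br)CC[C@]1(C)O[C@](C)(C=C)C#C[Si](C)(C)C | intermediate
25 | (3R)-3-{[(1S,2S,4S)-4-bromo-2-(but-3-yn-1-yl)-1,3,3-trimethylcyclohexyl]oxy}-3-methyl-5-(trimethylsilyl)pent-1-en-4-yne | C#CCC[C@H]1C(C)(C)[C@@H](Br)CC[C@]1(C)O[C@](C)(C=C)C#C[Si](C)(C)C | intermediate
26 | (3R)-3-{[(1S,2S,4S)-4-bromo-2-[(E)-4-iodo-3-methylbut-3-en-1-yl]-1,3,3-trimethylcyclohexyl]oxy}-3-methyl-5-(trimethylsilyl)pent-1-en-4-yne | I/C=C(\C)CC[C@H]1C(C)(C)[C@@H](Br)CC[C@]1(C)O[C@](C)(C=C)C#C[Si](C)(C)C | intermediate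
27 | 9-BBN adduct of 26 (boron on C5) | I/C=C(\C)CC[C@H]1C(C)(C)[C@@H](Br)CC[C@]1(C)O[C@](C)(CCB2C3CCCC2CCC3)C#C[Si](C)(C)C | intermediate
28 | (2R,5E,8aS,10S,12aS)-10-bromo-2,6,9,9,12a-pentamethyl-2-[(trimethylsilyl)ethynyl]-3,4,7,8,8a,9,10,11,12,12a-decahydro-2H-1-benzoxecine | C[Si](C)(C)C#C[C@@]1(C)CC/C=C(C)/CC[C@H]2C(C)(C)[C@@H](Br)CC[C@]2(C)O1 | intermediate
29 | (2R,5E,8aS,10S,12aS)-10-bromo-2-ethynyl-2,6,9,9,12a-pentamethyl-3,4,7,8,8a,9,10,11,12,12a-decahydro-2H-1-benzoxecine | C#C[C@@]1(C)CC/C=C(C)/CC[C@H]2C(C)(C)[C@@H](Br)CC[C@]2(C)O1 | intermediate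
30 | (2R,5E,8aS,10S,12aS)-10-bromo-2-ethenyl-2,6,9,9,12a-pentamethyl-3,4,7,8,8a,9,10,11,12,12a-decahydro-2H-1-benzoxecine | C=C[C@@]1(C)CC/C=C(C)/CC[C@H]2C(C)(C)[C@@H](Br)CC[C@]2(C)O1 | intermediate
31 | CNP0243863.1, the (6S,7S)-epoxide of 30 | C=C[C@@]1(C)CC[C@@H]2O[C@@]2(C)CC[C@H]2C(C)(C)[C@@H](Br)CC[C@]2(C)O1 | target

Total step count: 17. Longest linear sequence: 17 steps (1/2 → 31); compounds 7 and 20 are purchased.

Steps most likely to fail

Step 9. The alkene may displace the primary triflate too slowly, so that elimination, loss of the triflate to adventitious nucleophiles or acid-induced loss of the tert-butyl group before cyclisation compete, and the C11 cation may eliminate instead of being captured. The fallback sets out from 16 and comes back at 18. The primary alcohol is converted under Appel conditions (CBr4, PPh3, CH2Cl2, 0 °C) into the vicinal dibromide tert-butyl (2R,4R)-4,5-dibromo-3,3-dimethyl-2-(prop-1-en-2-yl)pentyl carbonate F1. AgOTf with 2,6-di-tert-butyl-4-methylpyridine in CH2Cl2/(CF3)2CHOH at −40 °C should then abstract the unhindered primary bromide with anchimeric assistance from the C14 bromine. Backside attack at the neopentyl C14 is not possible, so a discrete bromonium ion of unchanged C14 configuration results, and the same chair cyclisation with carbonate capture should give 18.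

Step 12. Methyl may be transferred instead of vinyl, the retentive delivery may erode, or the oxocarbenium ion may fragment at the tertiary C11–O bond. The fallback sets out from 22 and comes back at 23; it uses invertive attack by an external nucleophile and exchanges the roles of the two alkynes.
- Treatment of 22 with (triisopropylsilyl)(trimethylsilyl)acetylene and TiCl4 (CH2Cl2, −78 °C) should give the bis-alkynyl ether {(1R,3S,6S)-3-bromo-2,2,6-trimethyl-6-[3-methyl-1-(triisopropylsilyl)-5-(trimethylsilyl)penta-1,4-diyn-3-yl]oxycyclohexyl}methanol F2, the new alkynyl group entering anti to the departing O9.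
- Because the entering group now becomes the future C1=C2 vinyl and the original axial alkyne the C4=C5 vinyl, inversion leads to the same C3 configuration as in 23.
- K2CO3 in MeOH removes only the trimethylsilyl group to give the terminal alkyne F3.
- Semihydrogenation (H2, Pd/CaCO3–Pb(OAc)2, quinoline) gives the vinyl compound F4.
- Bu4NF gives the free enyne F5.
- C-silylation of the acetylide (LiN(SiMe3)2, Me3SiCl, then aqueous citric acid to cleave the O–Si bond) returns 23.

Step 15. β-Hydride elimination or protodeboronation of the alkylborane and intermolecular coupling may outrun closure of the strained (E)-cyclodecene-type ring. The fallback sets out from 23 and comes back at 28. Hydroboration of the vinyl group (9-BBN-H) and B-alkyl Suzuki coupling with vinyl bromide (Pd(dppf)Cl2, K3PO4) give the but-3-enyl ether F6. Triflation and copper-catalysed coupling with CH2=C(CH3)CH2MgCl (CuI, THF, −40 °C) give the diene F7. Ring-closing metathesis (second-generation Hoveyda–Grubbs catalyst, toluene, 80 °C, 1 mM) should then give 28 after separation from the (Z)-isomer, whose proportion is the weakness of this alternative.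

Further compounds
F1 | step 9 | tert-butyl (2R,4R)-4,5-dibromo-3,3-dimethyl-2-(prop-1-en-2-yl)pentyl carbonate | CC(C)(C)OC(=O)OC[C@H](C(C)=C)C(C)(C)[C@@H](Br)CBr
F2 | step 12 | {(1R,3S,6S)-3-bromo-2,2,6-trimethyl-6-[3-methyl-1-(triisopropylsilyl)-5-(trimethylsilyl)penta-1,4-diyn-3-yl]oxycyclohexyl}methanol | OC[C@H]1C(C)(C)[C@@H](Br)CC[C@]1(C)O[C@@](C)(C#C[Si](C(C)C)(C(C)C)C(C)C)C#C[Si](C)(C)C
F3 | step 12 | {(1R,3S,6S)-3-bromo-2,2,6-trimethyl-6-[3-methyl-1-(triisopropylsilyl)penta-1,4-diyn-3-yl]oxycyclohexyl}methanol | OC[C@H]1C(C)(C)[C@@H](Br)CC[C@]1(C)O[C@@](C)(C#C[Si](C(C)C)(C(C)C)C(C)C)C#C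
F4 | step 12 | {(1R,3S,6S)-3-bromo-2,2,6-trimethyl-6-[(R)-3-methyl-5-(triisopropylsilyl)pent-1-en-4-yn-3-yl]oxycyclohexyl}methanol | OC[C@H]1C(C)(C)[C@@H](Br)CC[C@]1(C)O[C@@](C)(C#C[Si](C(C)C)(C(C)C)C(C)C)C=C
F5 | step 12 | {(1R,3S,6S)-3-bromo-2,2,6-trimethyl-6-[(R)-3-methylpent-1-en-4-yn-3-yl]oxycyclohexyl}methanol | OC[C@H]1C(C)(C)[C@@H](Br)CC[C@]1(C)O[C@@](C)(C#C)C=C
F6 | step 15 | {(1R,3S,6S)-3-bromo-2,2,6-trimethyl-6-[(R)-3-methyl-1-(trimethylsilyl)hept-6-en-1-yn-3-yl]oxycyclohexyl}methanol | OC[C@H]1C(C)(C)[C@@H](Br)CC[C@]1(C)O[C@](C)(CCC=C)C#C[Si](C)(C)C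
F7 | step 15 | (3R)-3-{[(1S,2S,4S)-4-bromo-1,3,3-trimethyl-2-(3-methylbut-3-en-1-yl)cyclohexyl]oxy}-3-methyl-1-(trimethylsilyl)hept-6-en-1-yne | C=C(C)CC[C@H]1C(C)(C)[C@@H](Br)CC[C@]1(C)O[C@](C)(CCC=C)C#C[Si](C)(C)C
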